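The numbers in the tables are simulated on assumed constants, noise included.

In a one-step world every percent of substrate lost shows up at once as product, yet in the eta run the five peaks at 4.00 min sum to 83.0% of the charge. So there are steps in between, and what leads at the end hangs on which peak feeds side product A.

| setting | eta | beta | Thursday's | Monday's |
|---|---|---|---|---|
| substrate | 0.13 M | 0.065 M | 0.13 M | 0.13 M |
| partner | 0.195 M | 0.195 M | 0.200 M | 0.580 M |
| protic impurity | 4.4 mM | 6.5 mM | 6.50 mM | 6.50 mM |
| remark | run made earlier | run made earlier |  |  |
| time |  |  | 20 min | 20 min |

| run | time / min | side product A / % | intermediate C / % | substrate / % | side product B / % | target / % |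
|---|---|---|---|---|---|---|
| eta | 0.500 | 1.9 | 0.4 | 63.0 | 2.5 | 2.4 |
| eta | 1.33 | 2.4 | 5.1 | 44.1 | 11.6 | 6.3 |
| eta | 2.50 | 3.2 | 4.9 | 32.3 | 24.1 | 9.3 |
| eta | 4.00 | 7.5 | 3.5 | 23.1 | 36.6 | 12.3 |
| beta | 0.333 | 0.7 | 1.2 | 69.4 | 1.4 | 4.2 |
| beta | 0.667 | 0.8 | 1.3 | 55.6 | 4.3 | 5.5 |
| beta | 1.50 | 0.4 | 5.6 | 41.2 | 15.3 | 7.3 |
| beta | 4.00 | 9.8 | 6.8 | 22.1 | 35.0 | 13.3 |

(each reading ± 1 percentage point)



- which of these there is most of at the end, counted by the substrate in it, Thursday's (side product B / side product A / intermediate C / substrate / target)
- which of these there is most of at the end, counted by the substrate in it, Monday's (side product B / side product A / intermediate C / substrate / target)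
- amount of the one of these that there is most of at the end, in percent of the substrate charged, Thursday's
- amount of the one of these that there is most of at the end, in percent of the substrate charged, Monday's

1. Suppose side product A forms from one feeder, first-order in it. Integrating from zero, its amount is a constant times the area under the feeder's curve. Two runs give that constant independently, and a true feeder should give one number.

2. Take intermediate C as feeder, with trapezoid areas. Eta gives 0.516 min⁻¹ and beta 0.516 min⁻¹. Their mean, side product A made per unit area under the curve of intermediate C, is our drain constant, 0.516 min⁻¹.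

3. Take side product B as feeder instead. Eta gives 0.103 min⁻¹, but beta gives 0.136 min⁻¹. The two part, so we suspect this route. With a scatter of 1 percentage point on readings of 7.5% and 9.8%, that is a lean, not a proof.

4. We therefore treat side product B as an end product. It makes up 61.1% of the four later peaks at eta's last reading. Thursday's flask resembles eta, though with 6.50 mM of protic impurity against 4.4 mM, so we expect side product B to lead there at about that figure. Neither run varied the partner, so for Monday's flask we give no number.

5. The forecast says side product A at 62% for Thursday's and side product A at 50% for Monday's. It reads side product B as feeder, at 0.13 per minute, so that by the end it “has mostly become” side product A. For Thursday's leader, we differ.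

6. Thursday's flask gives side product B at 61.7%, and Monday's gives side product A at 57.5%.

    substrate + partner ⇌ intermediate A (K = 3.90 M⁻¹, k = 0.0887 M⁻¹ s⁻¹)
    substrate + partner → target (k = 0.00867 M⁻¹ s⁻¹)
    substrate → intermediate B (k = 0.00395 s⁻¹)
    partner + intermediate A ⇌ intermediate C (K = 42.7 M⁻¹, k = 0.0196 M⁻¹ s⁻¹)
    intermediate C → side product A (k = 0.00708 s⁻¹)
    intermediate B → side product B (k = 0.0269 s⁻¹)
    partner + protic impurity → quenched reagent (k = 2.88 M⁻¹ s⁻¹)

Side product B feeds no further step: Thursday's flask still holds 62.3% of it at 200 min. From 10.0 min to 20.0 min intermediate C falls roughly exponentially, so its area is the drop divided by the logarithm of the ratio, times the span. In Thursday's flask our drain constant, itself a reading with its scatter, turns that area into an estimate of 3.5 points of side product A, and the flask gains 2.9 points. In Monday's flask the same reckoning estimates 4.4 points, and the flask gains 3.7 points. The difference in partner is the main reason that Monday's side product B stands at 21.1% rather than 61.7%.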